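The ratio of larch's target to maple's, read at 18 min, is 1.26, on 3.00 times the starting material, so early target rises less than the charge does. The runs and the questions are these.

| flask | starting material | partner | catalyst | time |
|---|---|---|---|---|
| maple | 0.500 M | 0.400 M | 0.00250 M |  |
| ash | 0.250 M | 0.150 M | 0.00250 M |  |
| larch | 1.50 M | 0.400 M | 0.00250 M |  |
| cedar | 0.500 M | 0.400 M | 0.00500 M |  |
| alder | 0.250 M | 0.800 M | 0.00250 M | 64 min |

| maple run: time / min | maple run: [target] / M | ash run: time / min | ash run: [target] / M | larch run: time / min | larch run: [target] / M | cedar run: time / min | cedar run: [target] / M |
|---|---|---|---|---|---|---|---|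
| 2.6 | 0.015 | 2.6 | 0.011 | 2.6 | 0.014 | 2.6 | 0.026 |
| 4.9 | 0.017 | 4.9 | 0.014 | 4.9 | 0.025 | 4.9 | 0.052 |
| 9.3 | 0.052 | 9.3 | 0.027 | 9.3 | 0.052 | 9.3 | 0.084 |
| 18 | 0.074 | 18 | 0.040 | 18 | 0.093 | 18 | 0.149 |
| 34 | 0.128 | 34 | 0.064 | 34 | 0.162 | 34 | 0.218 |
| 64 | 0.160 | 64 | 0.079 | 64 | 0.240 | 64 | 0.243 |

(readings scatter by 0.003 M)

- Overall: starting material + partner -> target, with catalyst as catalyst.
- Constant volume, constant temperature.
- A reading of a species includes what of it is bound.
- An order is taken over about fifteen percent of the charge, up and down.

* the exponent of [partner] in the starting rate at the charge of the maple run (at the point where two percent of the starting material have become target)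
* the exponent of [catalyst] in the starting rate at the charge of the maple run (at the point where two percent of the starting material have become target)
* target in the alder run at 64 min, as a share of the starting material charged

Two chemists read these runs. Both see flasks that slow down. Take a flask's early rate as its target at 9.3 min and at 18 min added, over those two times added. Maple's early rate reads 0.00462 M min⁻¹, but it makes only 0.00107 M min⁻¹ on average between 34 min and 64 min. The first chemist says that catalyst dies once starting material runs low. The second says that catalyst lives and starting material leaks away by a road of its own.

The second chemist points to cedar at 34 min. If target were the one exit, cedar would still hold 0.282 M starting material, more than ash's whole charge of 0.250 M. Ash's catalyst works at that level, so that level is not low. The first chemist keeps one region. At 18 min, cedar holds 2.01 times maple's target, as a count of working catalyst says. By 64 min that ratio is 1.52.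

I side with the leak, and I carry one quantity: the charge time, the starting material charged divided by the early rate. It is how long the starting material charged would last at its early pace with no leak. The early rates read 0.00245 M min⁻¹ for ash, 0.00853 M min⁻¹ for cedar and 0.00531 M min⁻¹ for larch. The charge time for maple is 108 min, for ash 102 min, for cedar 58.6 min and for larch 282 min. At 64 min, maple has made 32.0% of its charge and ash 31.6%, and their charge times stand at a ratio of 1.06. Cedar, with a shorter charge time, has made 48.6%. Larch, with a longer one, has made 16.0%. Between maple and cedar, the share goes as charge time to the power 0.680, with the sign reversed.

Alder needs a starting rate. I split the catalyst's turnover time, catalyst over rate, into two waits. Maple against larch gives the wait for starting material: 0.106 min at maple's charge and 0.213 min at ash's and alder's. The wait for partner is then 0.435 min in maple, the longer one and so the rate-limiting step, and 0.806 min in ash. That wait goes as partner to the power 0.628 with the sign reversed, which gives 0.282 min in alder.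

So alder starts near 0.00506 M min⁻¹, with a charge time of 49.5 min. My share for alder is 54.5%. Weighting the partner power by its wait gives me a partner order of 0.505 in maple, and cedar's target over maple's at 18 min gives a catalyst order of 1.01.

The forecast, from the first chemist's side, gives 0.6 (0.4 to 0.85) for partner, 0.93 (0.8 to 1.08) for catalyst and 70% (52% to 88%) for alder, holding that “The catalyst seems to die when starting material is low”.

The flask gives 0.52 for partner, 1.0 for catalyst and 47.5% for alder.

    catalyst + starting material → catalyst-substrate complex (22.92 L mol⁻¹ min⁻¹)
    catalyst-substrate complex + partner → target + catalyst (15.78 L mol⁻¹ min⁻¹)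
    2 partner ⇌ idle reagent dimer, settled at all times (5.170 L mol⁻¹)
    starting material → decomposed substrate (0.03612 min⁻¹)

No step here removes catalyst, and starting material goes to decomposed substrate with a lifetime of 27.7 min. That lifetime is shorter than alder's charge time of 49.5 min. Cedar's charge time of 58.6 min also exceeds it. At its early pace, cedar would reach a quarter of its charge at 14.7 min; it got there at 15.0 min.

Readings and results stem from a simulated flask for substances that don't exist.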